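## Retrosynthetic overview
1. Ring D (the dihydrofuran) is made last. Cutting C1–C5' and C10–O gives the unprotected 2',6'-dihydroxy-4,4'-dimethoxychalcone and aristol-1(10)-ene-8,9-dione, the pairing presumed in the plant. The enedione is generated only in the flask from its acyloin, and both bonds plus C1 and C10 are set in one final operation.
2. The acyloin comes from aristolone by C9 oxygenation of its extended enolate, which moves the alkene from 9,10 to 1,10.
3. Ring C (the cyclopropane) comes from isopropylidene transfer to C6=C7 of a cross-conjugated dienone.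
4. Ring B comes from a Robinson annulation with methyl vinyl ketone. C4 comes from a catalytic asymmetric methyl conjugate addition to 2-methylcyclohexenone.
5. Ring order is A (bought), then B, C and D. The chalcone comes from one Claisen–Schmidt condensation.

Numbering: aristolane numbering is used. Ring A is C1–C5 and C10, ring B is C5–C10, and ring C is C6, C7 and C11. The α face carries the C4 and C5 methyls and the β face carries C11. Primed atoms belong to the chalcone A ring, with C1' bearing the carbonyl.

Assumption: the (R,S,S)-phosphoramidite named in step 1 is taken to give the 4R methyl centre; if the sense is opposite, its equally available mirror image is used and nothing else changes.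

## Route

Step 1
Reactants: 1 2-methylcyclohex-2-en-1-one
Product: 3 (R)-[(2,3-dimethylcyclohex-1-en-1-yl)oxy]trimethylsilane, via dimethylaluminium enolate 2 (not isolated)
Conditions: Me3Al (1.5 equiv), Cu(O2CC4H3S) (copper thiophene-2-carboxylate, 2 mol %), (11bR)-N,N-bis[(1S)-1-phenylethyl]dinaphtho[2,1-d:1',2'-f][1,3,2]dioxaphosphepin-4-amine (4 mol %), Et2O, −30 °C; then TMSOTf (1.6 equiv), −30 → 0 °C
Reagents that add atoms: trimethylaluminium C[Al](C)C; trimethylsilyl trifluoromethanesulfonate C[Si](C)(C)OS(=O)(=O)C(F)(F)F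
Why: In this copper-catalysed asymmetric conjugate addition the chiral phosphoramidite–copper methyl species adds to one enone face to set C4 (R), and O-silylation of the aluminium enolate locks the tetrasubstituted enolate regiochemistry for the next C–C bond.

Step 2
Reactants: 3 (R)-[(2,3-dimethylcyclohex-1-en-1-yl)oxy]trimethylsilane; 4 methyl vinyl ketone
Product: 6 (4aS,5R)-4a,5-dimethyl-4,4a,5,6,7,8-hexahydronaphthalen-2(3H)-one, via 1,5-diketone 5 (not isolated)
Conditions: BF3·OEt2 (1 equiv), i-PrOH (1 equiv), MeNO2, −20 °C; aqueous wash and solvent swap; then NaOMe (0.5 equiv), MeOH, rt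
Reagents that add atoms: none
Why: In this Robinson annulation (Mukaiyama–Michael addition then intramolecular aldol condensation) 4 approaches the enol silane anti to the pseudoaxial C4 methyl, so the C5 quaternary centre forms with its methyl cis to the C4 methyl (2S in 5, 4aS in 6), and base closes ring B.

Step 3
Reactants: 6 (4aS,5R)-4a,5-dimethyl-4,4a,5,6,7,8-hexahydronaphthalen-2(3H)-one
Product: 7 (4aR,5R)-4a,5-dimethyl-5,6,7,8-tetrahydronaphthalen-2(4aH)-one
Conditions: DDQ (1.5 equiv), 1,4-dioxane, reflux
Reagents that add atoms: none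
Why: DDQ dehydrogenation under neutral conditions goes through the kinetic C7 enol and gives the cross-conjugated 6,7-ene rather than the linear dienone, and no stereocentre is touched (4a reads R only through a priority change).

Step 4
Reactants: 7 (4aR,5R)-4a,5-dimethyl-5,6,7,8-tetrahydronaphthalen-2(4aH)-one; 8 isopropyldiphenylsulfonium tetrafluoroborate
Product: 9 aristolone, (4R,5R,6S,7R)-aristol-9-en-8-one
Conditions: 8 (1.6 equiv), t-BuLi (1.5 equiv), DME/THF, −78 °C; then 7, −78 → −20 °C; recrystallise (hexane) to raise ee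
Reagents that add atoms: none
Why: In this Corey–Chaykovsky-type cyclopropanation (Michael-initiated ring closure) only the disubstituted C6=C7 can accept the diphenylsulfonium isopropylide because C10 is fully substituted, attack at C6 comes anti to the axial C5 methyl, and cis closure on C7 sets 6S,7R with ring C on the β face.

Step 5
Reactants: 9 aristolone
Product: 11 (4R,5R,6S,7R,9S)-9-hydroxyaristol-1(10)-en-8-one (9α-OH acyloin), via potassium dienolate 10 (not isolated)
Conditions: KN(SiMe3)2 (1.3 equiv), THF, −78 → −20 °C; then 2-(phenylsulfonyl)-3-phenyloxaziridine (1.4 equiv), −78 °C; AcOH quench at −78 °C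
Reagents that add atoms: 2-(phenylsulfonyl)-3-phenyloxaziridine O=S(=O)(N1OC1c1ccccc1)c1ccccc1
Why: The α' hydrogen (C7–H) sits on the cyclopropane and is not removed, so γ-deprotonation at C1 gives the extended dienolate, which the Davis oxaziridine hydroxylates at its α carbon C9 from the α face (anti to ring C) with the alkene shifting to C1=C10, and the new 9S centre is erased in step 7.

Step 6
Reactants: 12 1-(2,6-dihydroxy-4-methoxyphenyl)ethan-1-one; 13 4-methoxybenzaldehyde
Product: 14 (E)-1-(2,6-dihydroxy-4-methoxyphenyl)-3-(4-methoxyphenyl)prop-2-en-1-one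
Conditions: KOH (50% aq), EtOH, 0 °C → rt, 48 h; cold 1 M HCl to pH 4
Reagents that add atoms: none
Why: In this Claisen–Schmidt condensation the acetophenone enolate adds to the non-enolisable aldehyde and E1cB loss of water gives the E-enone, while cold acidification keeps the 2',6'-dihydroxychalcone from closing to the flavanone.

Step 7
Reactants: 11 (9S)-9-hydroxyaristol-1(10)-en-8-one; 14 (E)-2',6'-dihydroxy-4,4'-dimethoxychalcone
Product: 17 target CNP0121765.1 with (1R,4R,5R,6S,7R,10S) configuration, via enedione 15 (not isolated), via Michael adduct 16 (not isolated)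
Conditions: Dess–Martin periodinane (1.05 equiv), CH2Cl2, 0 °C → rt; then 14 (1.2 equiv), Sc(OTf)3 (10 mol %), (CF3)2CHOH/CH2Cl2 1:3, −20 °C → rt; then PhI(OAc)2 (1.1 equiv), 0 °C
Reagents that add atoms: none
Why: Proposed new method: Dess–Martin oxidation of the acyloin unmasks 15, a β,γ-unsaturated 1,2-dicarbonyl whose s-cis dione chelates Sc(OTf)3 like the β,γ-unsaturated α-keto esters used in Friedel–Crafts conjugate additions of electron-rich phenols, so C5' of 14 (C3' and C5' are equivalent) attacks C1 along the chair-like axial α trajectory while the β face is roofed by the endo methyl of ring C; the diosphenol 16 then binds PhI(OAc)2 through its C9 enol oxygen and the adjacent C6'–OH displaces iodobenzene at C10 in a 5-exo SN2' sense (closest known types: trivalent-iodine α-oxygenation of ketones through enolonium species and oxidative cycloetherification of β-(2-hydroxyaryl) ketones to 2-acyl-2,3-dihydrobenzofurans), which restores the 8,9-dione and, because the ring fusion must be cis and C10 is open only anti to ring C, sets 1R and 10S together.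

## Compound list
1 | 2-methylcyclohex-2-en-1-one | CC1=CCCCC1=O | starting material
2 | dimethylaluminium (R)-2,3-dimethylcyclohex-1-en-1-olate | C[C@@H]1CCCC(O[Al](C)C)=C1C | intermediate
3 | (R)-[(2,3-dimethylcyclohex-1-en-1-yl)oxy]trimethylsilane | C[C@@H]1CCCC(O[Si](C)(C)C)=C1C | intermediate
4 | methyl vinyl ketone | C=CC(C)=O | starting material
5 | (2S,3R)-2,3-dimethyl-2-(3-oxobutyl)cyclohexan-1-one | C[C@@H]1CCCC(=O)[C@@]1(C)CCC(C)=O | intermediate
6 | (4aS,5R)-4a,5-dimethyl-4,4a,5,6,7,8-hexahydronaphthalen-2(3H)-one | C[C@@H]1CCCC2=CC(=O)CC[C@@]12C | intermediate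
7 | (4aR,5R)-4a,5-dimethyl-5,6,7,8-tetrahydronaphthalen-2(4aH)-one | C[C@@H]1CCCC2=CC(=O)C=C[C@@]12C | intermediate
8 | isopropyldiphenylsulfonium tetrafluoroborate | CC(C)[S+](c1ccccc1)c1ccccc1.F[B-](F)(F)F | starting material
9 | aristolone, (1aR,7R,7aR,7bS)-1,1,7,7a-tetramethyl-1,1a,4,5,6,7,7a,7b-octahydro-2H-cyclopropa[a]naphthalen-2-one | C[C@@H]1CCCC2=CC(=O)[C@@H]3[C@@H](C3(C)C)[C@@]12C | intermediate
10 | potassium aristola-1(10),8-dien-8-olate | C[C@@H]1CCC=C2C=C([O-])[C@@H]3[C@@H](C3(C)C)[C@@]12C.[K+] | intermediate
11 | (4R,5R,6S,7R,9S)-9-hydroxyaristol-1(10)-en-8-one | C[C@@H]1CCC=C2[C@H](O)C(=O)[C@@H]3[C@@H](C3(C)C)[C@@]12C | intermediate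
12 | 1-(2,6-dihydroxy-4-methoxyphenyl)ethan-1-one | CC(=O)c1c(O)cc(OC)cc1O | starting material
13 | 4-methoxybenzaldehyde | COc1ccc(C=O)cc1 | starting material
14 | (E)-1-(2,6-dihydroxy-4-methoxyphenyl)-3-(4-methoxyphenyl)prop-2-en-1-one | COc1ccc(/C=C/C(=O)c2c(O)cc(OC)cc2O)cc1 | intermediate
15 | (4R,5R,6S,7R)-aristol-1(10)-ene-8,9-dione | C[C@@H]1CCC=C2C(=O)C(=O)[C@@H]3[C@@H](C3(C)C)[C@@]12C | intermediate
16 | 1α-{2,4-dihydroxy-6-methoxy-3-[(E)-3-(4-methoxyphenyl)acryloyl]phenyl}-9-hydroxyaristol-9-en-8-one | COc1ccc(/C=C/C(=O)c2c(O)cc(OC)c(c2O)[C@H]2CC[C@@H](C)[C@@]3(C)C2=C(O)C(=O)[C@@H]2[C@H]3C2(C)C)cc1 | intermediate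
17 | CNP0121765.1: aristolane-8,9-dione cis-fused on its α face through C1 (to C5') and C10 (to O6') to the chalcone, (1R,4R,5R,6S,7R,10S) | COc1ccc(/C=C/C(=O)c2c(O)cc(OC)c3c2O[C@]24C(=O)C(=O)[C@@H]5[C@@H](C5(C)C)[C@@]2(C)[C@H](C)CC[C@H]34)cc1 | target

## Totals
Total steps: 7. Longest linear sequence: 6 (steps 1, 2, 3, 4, 5, 7).

## Steps most likely to fail

**Step 7.** Three things can go wrong here. Compound 15 can drift to its dienol tautomer. The neutral acylphloroglucinol may add too slowly. PhI(OAc)2 may attack the cinnamoyl phenol instead of the diosphenol.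

The fallback sets out from 11 and 12 and comes back to the route at 17. It leaves the cinnamoyl arm off until ring D is closed. Compound 11 is oxidised to 15 as before and met by the sodium phenolate of 12 (NaH, THF, −20 °C). This is a much stronger carbon nucleophile, and it has no enone and no flavanone channel. The product is 1α-(3-acetyl-2,4-dihydroxy-6-methoxyphenyl)-9-hydroxyaristol-9-en-8-one F1. PhI(OAc)2 in (CF3)2CHOH closes it to the ring D acetophenone hybrid F2. A BF3·OEt2-mediated Claisen–Schmidt condensation of F2 with 13 (dioxane, rt, then MeOH to break the boron chelate) then gives 17. This last step avoids hydroxide, which would cause benzilic acid contraction of the non-enolisable 8,9-dione.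

**Step 5.** The dienolate may be oxygenated at C1 (γ) instead of C9, or 11 may isomerise to the conjugated diosphenol.

The fallback sets out from 9 and comes back at 15, inside the flask of step 7. It places oxygen on C9 through the enone π bond instead of the enolate. Weitz–Scheffer epoxidation (H2O2, NaOH, MeOH, 0 °C, attack anti to ring C) gives 9α,10α-epoxyaristolan-8-one F3. Catalytic H2SO4 in AcOH isomerises it to the diosphenol 9-hydroxyaristol-9-en-8-one F4. DDQ (1 equiv, CH2Cl2, rt) abstracts hydride from C1 of this enol to give 15, which is used at once with 14.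

**Step 4.** C6 is neopentyl, so the bulky ylide may add 1,2 to give an epoxide, or may not add at all.

The fallback sets out from 7 and comes back at 9. It replaces the ylide by a dipolar cycloaddition. 2-Diazopropane F5 (from acetone hydrazone, Ag2O, Et2O, −20 °C) adds to C6=C7 from the β face, with its carbon on C6. This gives the 1-pyrazoline F6. Immediate irradiation (350 nm, Et2O, −20 °C) expels nitrogen and closes ring C to 9.

## Further compounds
F1 | step 7 | 1α-(3-acetyl-2,4-dihydroxy-6-methoxyphenyl)-9-hydroxyaristol-9-en-8-one | CC(=O)c1c(O)cc(OC)c(c1O)[C@H]1CC[C@@H](C)[C@@]2(C)C1=C(O)C(=O)[C@@H]1[C@H]2C1(C)C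
F2 | step 7 | ring D acetophenone hybrid, the target skeleton with acetyl in place of the 4-methoxycinnamoyl group, (1R,4R,5R,6S,7R,10S) | CC(=O)c1c(O)cc(OC)c2c1O[C@]13C(=O)C(=O)[C@@H]4[C@@H](C4(C)C)[C@@]1(C)[C@H](C)CC[C@H]23
F3 | step 5 | 9α,10α-epoxyaristolan-8-one | C[C@@H]1CCC[C@@]23O[C@@H]2C(=O)[C@@H]2[C@@H](C2(C)C)[C@@]13C
F4 | step 5 | 9-hydroxyaristol-9-en-8-one | C[C@@H]1CCCC2=C(O)C(=O)[C@@H]3[C@@H](C3(C)C)[C@@]12C
F5 | step 4 | 2-diazopropane | CC(C)=[N+]=[N-]
F6 | step 4 | 1-pyrazoline from β-face addition of 2-diazopropane to C6=C7 of 7 (CMe2 on C6, N on C7) | C[C@@H]1CCCC2=CC(=O)[C@H]3N=NC(C)(C)[C@H]3[C@@]12C
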